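## Retrosynthetic overview

1. Locants: tetralin C1 carries the side chain, C4 the methyl, C5/C6 the oxygens, C7 the CO2H; side chain C11 (on C1) to C16 (CH2O), with C15 bearing the methyl. The caffeate is put on last as its dimethyl ether and all four aryl methyl ethers are cleaved in one BBr3 step; CO2H comes from ortho-lithiation/CO2 at C7.
2. C13=C14 Wittig disconnection: a C13 aldehyde plus a chiral-pool hydroxy-phosphonium ylide that carries C15; the alkene is then hydrogenated.
3. Key C1–C11 bond: the cis-tetralol carbamate is lithiated at C1 (α-oxy carbanion) and joined to a chiral β-boryl ester (homoenolate equivalent) by 1,2-metallate shift, then protodeboronated. This sets C1 and C11 and the 1,4-trans relationship.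
4. C4 and the tetralone: Ni-catalysed stereoconvergent Negishi coupling of a zinc homoenolate with a racemic benzylic chloride, then Friedel–Crafts acylation.
5. Ring order: the aromatic ring is bought (2,3-dimethoxybenzaldehyde); the saturated ring is the only ring formed (step 3).

Assumption: for the chiral catalysts in steps 2 and 6 the ligand enantiomer named is taken to give the configuration drawn; if the sense of induction is opposite, the mirror-image ligand is used.

## Route

Step 1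
Reactants: 1 2,3-dimethoxybenzaldehyde
Product: 2 rac-1-(2,3-dimethoxyphenyl)ethan-1-ol
Conditions: MeMgBr, THF, 0 °C; aq. NH4Cl
Reagents that add atoms: methylmagnesium bromide, C[Mg]Br
Why: Grignard 1,2-addition to the aldehyde gives the secondary benzylic alcohol, made racemic on purpose because the next coupling is stereoconvergent.

Step 2
Reactants: 2 rac-1-(2,3-dimethoxyphenyl)ethan-1-ol; 3 ethyl 3-bromopropanoate
Product: 7 (4R)-4-(2,3-dimethoxyphenyl)pentanoic acid, via benzylic chloride 4 (not isolated), via zinc homoenolate 5 (not isolated), via ethyl ester 6 (not isolated)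
Conditions: SOCl2, CH2Cl2, 0 °C, evaporate; 3, Zn dust, I2 (5 mol %), DMA, 70 °C (separate flask); NiBr2·glyme (10 mol %), (S)-iPr-Pybox (13 mol %), DMA, 0 °C; then LiOH, THF–H2O, rt; 1 M HCl
Reagents that add atoms: lithium hydroxide, [Li+].[OH-]
Why: Chlorination followed by a stereoconvergent nickel-catalysed Negishi cross-coupling with the ester-bearing zinc homoenolate forges C3–C4, because both enantiomers of 4 give the same planar benzylic radical, which the chiral Ni–pybox complex captures on one face to set C4 as R; saponification in the same pot lets the acid be purified by acid–base extraction.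

Step 3
Reactants: 7 (4R)-4-(2,3-dimethoxyphenyl)pentanoic acid
Product: 9 (4R)-5,6-dimethoxy-4-methyl-3,4-dihydronaphthalen-1(2H)-one, via mixed trifluoroacetic anhydride 8 (not isolated)
Conditions: (CF3CO)2O, CH2Cl2, 0 °C to rt
Reagents that add atoms: none
Why: Intramolecular Friedel–Crafts acylation through the mixed anhydride closes the six-membered ring at the only free ortho position, which is para to a methoxy group, without touching the C4 stereocenter.

Step 4
Reactants: 9 (4R)-5,6-dimethoxy-4-methyl-3,4-dihydronaphthalen-1(2H)-one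
Product: 10 (1S,4R)-5,6-dimethoxy-4-methyl-1,2,3,4-tetrahydronaphthalen-1-ol (cis)
Conditions: RuCl[(S,S)-TsDPEN](p-cymene) (1 mol %), HCO2H–Et3N 5:2, rt
Reagents that add atoms: none
Why: Noyori–Ikariya asymmetric transfer hydrogenation with the (S,S) catalyst gives the (1S) carbinol, matched with the substrate's preference for hydride attack anti to the pseudoaxial C4 methyl, so the cis alcohol results and any (4S) ketone carried from step 2 becomes a separable trans diastereomer.

Step 5
Reactants: 10 (1S,4R)-5,6-dimethoxy-4-methyl-1,2,3,4-tetrahydronaphthalen-1-ol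
Product: 11 (1S,4R)-5,6-dimethoxy-4-methyl-1,2,3,4-tetrahydronaphthalen-1-yl N,N-diisopropylcarbamate
Conditions: NaH, THF, 0 °C; iPr2NCOCl, reflux
Reagents that add atoms: N,N-diisopropylcarbamoyl chloride, CC(C)N(C(C)C)C(Cl)=O
Why: O-carbamoylation of the alkoxide (retention at C1) installs the group that directs benzylic lithiation and later serves as the leaving group.

Step 6
Reactants: 12 tert-butyl (E)-but-2-enoate
Product: 13 tert-butyl (3S)-3-(4,4,5,5-tetramethyl-1,3,2-dioxaborolan-2-yl)butanoate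
Conditions: B2pin2, CuCl (3 mol %), NaOtBu (9 mol %), (S,RP)-Josiphos SL-J001-2 (3 mol %), MeOH (2 equiv), THF, rt
Reagents that add atoms: bis(pinacolato)diboron, CC1(C)OB(OC1(C)C)B1OC(C)(C)C(C)(C)O1
Why: Copper-catalysed enantioselective conjugate borylation (boryl-copper 1,4-addition, then protonation by methanol) sets the C–B stereocenter as S under ligand control and turns the electrophilic β-carbon of the enoate into a configurationally stable homoenolate equivalent.

Step 7
Reactants: 11 (1S,4R)-5,6-dimethoxy-4-methyl-1,2,3,4-tetrahydronaphthalen-1-yl N,N-diisopropylcarbamate; 13 tert-butyl (3S)-3-(4,4,5,5-tetramethyl-1,3,2-dioxaborolan-2-yl)butanoate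
Product: 16 tert-butyl (3S)-3-[(1S,4R)-5,6-dimethoxy-4-methyl-1-(4,4,5,5-tetramethyl-1,3,2-dioxaborolan-2-yl)-1,2,3,4-tetrahydronaphthalen-1-yl]butanoate, via lithiated carbamate 14 (not isolated), via boronate complex 15 (not isolated)
Conditions: s-BuLi (1.2 equiv), Et2O, −78 °C; 13 (1.5 equiv), −78 °C; MgBr2·OEt2–MeOH, −78 °C to rt; aq. NH4Cl
Reagents that add atoms: none
Why: Lithiation–borylation (Hoppe-type α-oxy carbanion, then Matteson-type 1,2-metallate rearrangement): s-BuLi removes the benzylic proton α to the carbamate with retention, the boronic ester is captured with retention, and the ester β-carbon (the homoenolate carbon) migrates from boron to C1 with retention of its own configuration and anti to the departing carbamate, so the former ketone carbon and the former enoate β-carbon are joined, C11 is S and the new C–C bond is trans to the C4 methyl.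

Step 8
Reactants: 16 tert-butyl (3S)-3-[(1S,4R)-5,6-dimethoxy-4-methyl-1-(4,4,5,5-tetramethyl-1,3,2-dioxaborolan-2-yl)-1,2,3,4-tetrahydronaphthalen-1-yl]butanoate
Product: 17 tert-butyl (3S)-3-[(1S,4R)-5,6-dimethoxy-4-methyl-1,2,3,4-tetrahydronaphthalen-1-yl]butanoate
Conditions: TBAF·3H2O, n-pentane–toluene, 45 °C
Reagents that add atoms: none
Why: Fluoride-promoted protodeboronation of the tertiary benzylic boronic ester proceeds with retention (front-side protonation of the fluoroboronate), so hydrogen takes the place of boron cis to the C4 methyl and the 1,4-trans tetralin with the (S)-C11 neighbour is obtained.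

Step 9
Reactants: 17 tert-butyl (3S)-3-[(1S,4R)-5,6-dimethoxy-4-methyl-1,2,3,4-tetrahydronaphthalen-1-yl]butanoate
Product: 18 (3S)-3-[(1S,4R)-5,6-dimethoxy-4-methyl-1,2,3,4-tetrahydronaphthalen-1-yl]butanal
Conditions: DIBAL-H (1.1 equiv), CH2Cl2, −78 °C; Rochelle salt
Reagents that add atoms: none
Why: Partial ester reduction with DIBAL-H stops at the aldehyde because the tetrahedral aluminium hemiacetal is stable at −78 °C, and no stereocenter is α to the carbonyl, so nothing can epimerise.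

Step 10
Reactants: 19 (2S)-3-bromo-2-methylpropan-1-ol
Product: 20 [(2S)-3-hydroxy-2-methylpropyl]triphenylphosphonium bromide
Conditions: PPh3, MeCN, reflux
Reagents that add atoms: triphenylphosphine, c1ccc(cc1)P(c1ccccc1)c1ccccc1
Why: SN2 quaternisation of the primary bromide by triphenylphosphine leaves the chiral-pool stereocenter (the future C15) untouched.

Step 11
Reactants: 18 (3S)-3-[(1S,4R)-5,6-dimethoxy-4-methyl-1,2,3,4-tetrahydronaphthalen-1-yl]butanal; 20 [(2S)-3-hydroxy-2-methylpropyl]triphenylphosphonium bromide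
Product: 22 (2R,3Z,6S)-6-[(1S,4R)-5,6-dimethoxy-4-methyl-1,2,3,4-tetrahydronaphthalen-1-yl]-2-methylhept-3-en-1-ol, via oxido ylide 21 (not isolated)
Conditions: 20 (1.5 equiv), KHMDS (3.0 equiv), THF, 0 °C; then 18, −78 °C to rt; aq. NH4Cl
Reagents that add atoms: none
Why: Wittig olefination with the non-stabilised oxido ylide (one equivalent of base for OH, one for the ylide) joins C13 to C14 and brings in C15 with its configuration fixed, the mainly Z geometry being irrelevant because the alkene is hydrogenated next.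

Step 12
Reactants: 22 (2R,3Z,6S)-6-[(1S,4R)-5,6-dimethoxy-4-methyl-1,2,3,4-tetrahydronaphthalen-1-yl]-2-methylhept-3-en-1-ol
Product: 23 (2R,6S)-6-[(1S,4R)-5,6-dimethoxy-4-methyl-1,2,3,4-tetrahydronaphthalen-1-yl]-2-methylheptan-1-ol
Conditions: H2 (1 atm), Pt/C, EtOAc, rt
Reagents that add atoms: none
Why: Heterogeneous hydrogenation of the disubstituted alkene, with platinum rather than palladium to suppress alkene migration toward the allylic C15 stereocenter, so no stereocenter is disturbed.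

Step 13
Reactants: 23 (2R,6S)-6-[(1S,4R)-5,6-dimethoxy-4-methyl-1,2,3,4-tetrahydronaphthalen-1-yl]-2-methylheptan-1-ol
Product: 25 (5R,8S)-8-[(2S,6R)-7-hydroxy-6-methylheptan-2-yl]-3,4-dimethoxy-5-methyl-5,6,7,8-tetrahydronaphthalene-2-carboxylic acid, via dilithio species 24 (not isolated)
Conditions: n-BuLi (3.5 equiv), TMEDA, Et2O, 0 °C to rt; CO2, −78 °C to rt; 1 M HCl
Reagents that add atoms: carbon dioxide, O=C=O
Why: Directed ortho-metalation: after deprotonation of the alcohol, the only ring C–H ortho to a methoxy group (tetralin C7) is lithiated and carboxylated, while the alkoxide takes up CO2 only reversibly and returns as the alcohol on acidic work-up.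

Step 14
Reactants: 25 (5R,8S)-8-[(2S,6R)-7-hydroxy-6-methylheptan-2-yl]-3,4-dimethoxy-5-methyl-5,6,7,8-tetrahydronaphthalene-2-carboxylic acid; 26 (2E)-3-(3,4-dimethoxyphenyl)prop-2-enoic acid
Product: 29 (5R,8S)-8-[(2S,6R)-7-{[(2E)-3-(3,4-dimethoxyphenyl)prop-2-enoyl]oxy}-6-methylheptan-2-yl]-3,4-dimethoxy-5-methyl-5,6,7,8-tetrahydronaphthalene-2-carboxylic acid, via cinnamoyl chloride 27 (not isolated), via mixed anhydride ester 28 (not isolated)
Conditions: 26 (2.5 equiv), (COCl)2, DMF (cat.), CH2Cl2, 0 °C to rt, evaporate; then 25, pyridine, DMAP (10 mol %), CH2Cl2, 0 °C to rt; then H2O–THF, rt; 1 M HCl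
Reagents that add atoms: none
Why: DMAP-catalysed acylation of the primary alcohol by the acid chloride, in which the hindered aryl carboxylic acid is only converted into a mixed anhydride that water cleaves back to the acid, so no protecting group is needed.

Step 15
Reactants: 29 (5R,8S)-8-[(2S,6R)-7-{[(2E)-3-(3,4-dimethoxyphenyl)prop-2-enoyl]oxy}-6-methylheptan-2-yl]-3,4-dimethoxy-5-methyl-5,6,7,8-tetrahydronaphthalene-2-carboxylic acid
Product: 30 (5R,8S)-8-[(2S,6R)-7-{[(2E)-3-(3,4-dihydroxyphenyl)prop-2-enoyl]oxy}-6-methylheptan-2-yl]-3,4-dihydroxy-5-methyl-5,6,7,8-tetrahydronaphthalene-2-carboxylic acid (CNP0492979.1)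
Conditions: BBr3 (10 equiv), CH2Cl2, −78 to 0 °C; MeOH–H2O
Reagents that add atoms: none
Why: Lewis-acid ether cleavage by BBr3 (complexation, then bromide attack on each methyl group, chelation-assisted next to CO2H) removes all four aryl methyl ethers at a temperature at which the β-branched primary alkyl cinnamate and its alkene survive.

## Compound list

1 | 2,3-dimethoxybenzaldehyde | COc1cccc(C=O)c1OC | starting material
2 | rac-1-(2,3-dimethoxyphenyl)ethan-1-ol | COc1cccc(C(C)O)c1OC | intermediate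
3 | ethyl 3-bromopropanoate | CCOC(=O)CCBr | starting material
4 | rac-1-(1-chloroethyl)-2,3-dimethoxybenzene | COc1cccc(C(C)Cl)c1OC | intermediate
5 | (3-ethoxy-3-oxopropyl)zinc bromide | CCOC(=O)CC[Zn]Br | intermediate
6 | ethyl (4R)-4-(2,3-dimethoxyphenyl)pentanoate | CCOC(=O)CC[C@@H](C)c1cccc(OC)c1OC | intermediate
7 | (4R)-4-(2,3-dimethoxyphenyl)pentanoic acid | OC(=O)CC[C@@H](C)c1cccc(OC)c1OC | intermediate
8 | (4R)-4-(2,3-dimethoxyphenyl)pentanoic trifluoroacetic anhydride | FC(F)(F)C(=O)OC(=O)CC[C@@H](C)c1cccc(OC)c1OC | intermediate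
9 | (4R)-5,6-dimethoxy-4-methyl-3,4-dihydronaphthalen-1(2H)-one | O=C1CC[C@@H](C)c2c1ccc(OC)c2OC | intermediate
10 | (1S,4R)-5,6-dimethoxy-4-methyl-1,2,3,4-tetrahydronaphthalen-1-ol | O[C@H]1CC[C@@H](C)c2c1ccc(OC)c2OC | intermediate
11 | (1S,4R)-5,6-dimethoxy-4-methyl-1,2,3,4-tetrahydronaphthalen-1-yl N,N-diisopropylcarbamate | CC(C)N(C(C)C)C(=O)O[C@H]1CC[C@@H](C)c2c1ccc(OC)c2OC | intermediate
12 | tert-butyl (E)-but-2-enoate | C/C=C/C(=O)OC(C)(C)C | starting material
13 | tert-butyl (3S)-3-(4,4,5,5-tetramethyl-1,3,2-dioxaborolan-2-yl)butanoate | CC(C)(C)OC(=O)C[C@H](C)B1OC(C)(C)C(C)(C)O1 | intermediate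
14 | (1S,4R)-1-lithio-5,6-dimethoxy-4-methyl-1,2,3,4-tetrahydronaphthalen-1-yl N,N-diisopropylcarbamate | CC(C)N(C(C)C)C(=O)O[C@@]1([Li])CC[C@@H](C)c2c1ccc(OC)c2OC | intermediate
15 | lithium [(1S,4R)-1-(N,N-diisopropylcarbamoyloxy)-5,6-dimethoxy-4-methyl-1,2,3,4-tetrahydronaphthalen-1-yl][(2S)-4-tert-butoxy-4-oxobutan-2-yl](pinacolato)borate | [Li+].CC(C)N(C(C)C)C(=O)O[C@@]1([B-]3(OC(C)(C)C(C)(C)O3)[C@@H](C)CC(=O)OC(C)(C)C)CC[C@@H](C)c2c1ccc(OC)c2OC | intermediate
16 | tert-butyl (3S)-3-[(1S,4R)-5,6-dimethoxy-4-methyl-1-(4,4,5,5-tetramethyl-1,3,2-dioxaborolan-2-yl)-1,2,3,4-tetrahydronaphthalen-1-yl]butanoate | CC(C)(C)OC(=O)C[C@H](C)[C@]1(B3OC(C)(C)C(C)(C)O3)CC[C@@H](C)c2c1ccc(OC)c2OC | intermediate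
17 | tert-butyl (3S)-3-[(1S,4R)-5,6-dimethoxy-4-methyl-1,2,3,4-tetrahydronaphthalen-1-yl]butanoate | CC(C)(C)OC(=O)C[C@H](C)[C@@H]1CC[C@@H](C)c2c1ccc(OC)c2OC | intermediate
18 | (3S)-3-[(1S,4R)-5,6-dimethoxy-4-methyl-1,2,3,4-tetrahydronaphthalen-1-yl]butanal | O=CC[C@H](C)[C@@H]1CC[C@@H](C)c2c1ccc(OC)c2OC | intermediate
19 | (2S)-3-bromo-2-methylpropan-1-ol | C[C@H](CBr)CO | starting material
20 | [(2S)-3-hydroxy-2-methylpropyl]triphenylphosphonium bromide | C[C@H](C[P+](c1ccccc1)(c1ccccc1)c1ccccc1)CO.[Br-] | intermediate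
21 | potassium (2S)-2-methyl-3-(triphenyl-λ5-phosphanylidene)propan-1-olate | C[C@H](C=P(c1ccccc1)(c1ccccc1)c1ccccc1)C[O-].[K+] | intermediate
22 | (2R,3Z,6S)-6-[(1S,4R)-5,6-dimethoxy-4-methyl-1,2,3,4-tetrahydronaphthalen-1-yl]-2-methylhept-3-en-1-ol | OC[C@H](C)/C=C\C[C@H](C)[C@@H]1CC[C@@H](C)c2c1ccc(OC)c2OC | intermediate
23 | (2R,6S)-6-[(1S,4R)-5,6-dimethoxy-4-methyl-1,2,3,4-tetrahydronaphthalen-1-yl]-2-methylheptan-1-ol | OC[C@H](C)CCC[C@H](C)[C@@H]1CC[C@@H](C)c2c1ccc(OC)c2OC | intermediate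
24 | lithium (2R,6S)-6-[(1S,4R)-7-lithio-5,6-dimethoxy-4-methyl-1,2,3,4-tetrahydronaphthalen-1-yl]-2-methylheptan-1-olate | [Li]OC[C@H](C)CCC[C@H](C)[C@@H]1CC[C@@H](C)c2c1cc([Li])c(OC)c2OC | intermediate
25 | (5R,8S)-8-[(2S,6R)-7-hydroxy-6-methylheptan-2-yl]-3,4-dimethoxy-5-methyl-5,6,7,8-tetrahydronaphthalene-2-carboxylic acid | OC[C@H](C)CCC[C@H](C)[C@@H]1CC[C@@H](C)c2c1cc(C(=O)O)c(OC)c2OC | intermediate
26 | (2E)-3-(3,4-dimethoxyphenyl)prop-2-enoic acid | COc1ccc(/C=C/C(=O)O)cc1OC | starting material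
27 | (2E)-3-(3,4-dimethoxyphenyl)prop-2-enoyl chloride | COc1ccc(/C=C/C(=O)Cl)cc1OC | intermediate
28 | mixed anhydride of 29 (at its aryl CO2H) with (2E)-3-(3,4-dimethoxyphenyl)prop-2-enoic acid | COc1ccc(/C=C/C(=O)OC[C@H](C)CCC[C@H](C)[C@@H]2CC[C@@H](C)c3c2cc(C(=O)OC(=O)/C=C/c2ccc(OC)c(OC)c2)c(OC)c3OC)cc1OC | intermediate
29 | (5R,8S)-8-[(2S,6R)-7-{[(2E)-3-(3,4-dimethoxyphenyl)prop-2-enoyl]oxy}-6-methylheptan-2-yl]-3,4-dimethoxy-5-methyl-5,6,7,8-tetrahydronaphthalene-2-carboxylic acid | COc1ccc(/C=C/C(=O)OC[C@H](C)CCC[C@H](C)[C@@H]2CC[C@@H](C)c3c2cc(C(=O)O)c(OC)c3OC)cc1OC | intermediate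
30 | (5R,8S)-8-[(2S,6R)-7-{[(2E)-3-(3,4-dihydroxyphenyl)prop-2-enoyl]oxy}-6-methylheptan-2-yl]-3,4-dihydroxy-5-methyl-5,6,7,8-tetrahydronaphthalene-2-carboxylic acid | C[C@H](CCC[C@H](C)[C@@H]1CC[C@@H](C)c2c1cc(C(=O)O)c(O)c2O)COC(=O)/C=C/c1ccc(O)c(O)c1 | target

## Step count and risk

Total step count: 15. Longest linear sequence: 13 (steps 1–5, 7–9, 11–15); steps 6 and 10 make the two side reagents.

Steps most likely to fail:

Step 7. The lithiated carbamate is a hindered, electron-rich benzylic anion and boronate 13 is a secondary boronic ester with an enolisable ester. Ate-complex formation may lose to proton transfer from the ester α-CH2 or to attack on the ester. Fallback: finish the side chain on boron first, so that the boronate has no carbonyl. Setting out from 13, DIBAL-H at −78 °C gives (3S)-3-(4,4,5,5-tetramethyl-1,3,2-dioxaborolan-2-yl)butanal F1. Wittig reaction with ylide 21 gives (2R,3Z,6S)-2-methyl-6-(4,4,5,5-tetramethyl-1,3,2-dioxaborolan-2-yl)hept-3-en-1-ol F2. Silylation (TBSCl, imidazole) gives its tert-butyldimethylsilyl ether F3, and hydrogenation over Pt/C gives the saturated silyl ether boronate F4. Lithiation–borylation of 11 with F4 under the step 7 conditions gives the tertiary boronic ester F5. TBAF·3H2O then removes boron (retention) and silicon together and the route is rejoined at 23.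

Step 2. The ortho-methoxy group may lower the yield or the enantioselectivity of the nickel coupling, and the electron-rich chloride 4 can eliminate to the styrene. Fallback: build the same acid by acyl-anion chemistry and asymmetric hydrogenation. Setting out from 1, a Stetter reaction with ethyl acrylate (3-benzyl-5-(2-hydroxyethyl)-4-methylthiazolium chloride, Et3N, EtOH, 80 °C) gives ethyl 4-(2,3-dimethoxyphenyl)-4-oxobutanoate F6. Wittig methylenation (Ph3P=CH2, THF) gives ethyl 4-(2,3-dimethoxyphenyl)pent-4-enoate F7. Saponification (LiOH) gives 4-(2,3-dimethoxyphenyl)pent-4-enoic acid F8. Carboxyl-directed asymmetric hydrogenation with [Ir(cod)(SIPHOX)]BArF (ligand enantiomer chosen for R), H2 and Et3N in MeOH gives the acid, and the route is rejoined at 7.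

Step 15. BBr3 may cleave or hydrobrominate the cinnamate while removing four methyl ethers. Fallback: demethylate before the caffeate exists and then build the caffeate from a malonate. Setting out from 25, BBr3 (CH2Cl2, −78 to 0 °C) gives (5R,8S)-3,4-dihydroxy-8-[(2S,6R)-7-hydroxy-6-methylheptan-2-yl]-5-methyl-5,6,7,8-tetrahydronaphthalene-2-carboxylic acid F9. Heating with Meldrum's acid (toluene, 90 °C) acylates the aliphatic hydroxyl to give the malonic half ester F10. Knoevenagel–Doebner condensation with 3,4-dihydroxybenzaldehyde (pyridine, cat. piperidine, 60 °C, loss of CO2) gives the target, and the route is rejoined at 30.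

Further compounds

F1 | step 7 | (3S)-3-(4,4,5,5-tetramethyl-1,3,2-dioxaborolan-2-yl)butanal | O=CC[C@H](C)B1OC(C)(C)C(C)(C)O1
F2 | step 7 | (2R,3Z,6S)-2-methyl-6-(4,4,5,5-tetramethyl-1,3,2-dioxaborolan-2-yl)hept-3-en-1-ol | OC[C@H](C)/C=C\C[C@H](C)B1OC(C)(C)C(C)(C)O1
F3 | step 7 | tert-butyldimethyl{[(2R,3Z,6S)-2-methyl-6-(4,4,5,5-tetramethyl-1,3,2-dioxaborolan-2-yl)hept-3-en-1-yl]oxy}silane | CC(C)(C)[Si](C)(C)OC[C@H](C)/C=C\C[C@H](C)B1OC(C)(C)C(C)(C)O1
F4 | step 7 | tert-butyldimethyl{[(2R,6S)-2-methyl-6-(4,4,5,5-tetramethyl-1,3,2-dioxaborolan-2-yl)heptyl]oxy}silane | CC(C)(C)[Si](C)(C)OC[C@H](C)CCC[C@H](C)B1OC(C)(C)C(C)(C)O1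
F5 | step 7 | tert-butyl{[(2R,6S)-6-[(1S,4R)-5,6-dimethoxy-4-methyl-1-(4,4,5,5-tetramethyl-1,3,2-dioxaborolan-2-yl)-1,2,3,4-tetrahydronaphthalen-1-yl]-2-methylheptyl]oxy}dimethylsilane | CC(C)(C)[Si](C)(C)OC[C@H](C)CCC[C@H](C)[C@]1(B3OC(C)(C)C(C)(C)O3)CC[C@@H](C)c2c1ccc(OC)c2OC
F6 | step 2 | ethyl 4-(2,3-dimethoxyphenyl)-4-oxobutanoate | CCOC(=O)CCC(=O)c1cccc(OC)c1OC
F7 | step 2 | ethyl 4-(2,3-dimethoxyphenyl)pent-4-enoate | CCOC(=O)CCC(=C)c1cccc(OC)c1OC
F8 | step 2 | 4-(2,3-dimethoxyphenyl)pent-4-enoic acid | OC(=O)CCC(=C)c1cccc(OC)c1OC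
F9 | step 15 | (5R,8S)-3,4-dihydroxy-8-[(2S,6R)-7-hydroxy-6-methylheptan-2-yl]-5-methyl-5,6,7,8-tetrahydronaphthalene-2-carboxylic acid | OC[C@H](C)CCC[C@H](C)[C@@H]1CC[C@@H](C)c2c1cc(C(=O)O)c(O)c2O
F10 | step 15 | (5R,8S)-8-[(2S,6R)-7-[(carboxyacetyl)oxy]-6-methylheptan-2-yl]-3,4-dihydroxy-5-methyl-5,6,7,8-tetrahydronaphthalene-2-carboxylic acid | OC(=O)CC(=O)OC[C@H](C)CCC[C@H](C)[C@@H]1CC[C@@H](C)c2c1cc(C(=O)O)c(O)c2O
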